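**Retrosynthetic overview**

1. The ring carbons are lettered Ca–Cp in the order of the target SMILES (Ca carries the C19 methylidene, Cb the acetate, Co and Cp the hydroxyls). The plan rests on the tetrasubstituted Ch=Ci olefin, the one edge shared by the cyclohexene (Ch, Ci, Cj, Cn, Co, Cp) and the eleven-membered ring (Ca–Ck). Cut as a metathesis bond, it leaves a Ch methylidene and a Cj isopropenyl group on an unstrained thirteen-membered ring (Ca–Ch, Cp, Co, Cn, Cj, Ck). That ring shares the segment Cn–Cj–Ck with the cyclopentane, giving a bicyclo[10.2.1]pentadecane.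
2. The thirteen-membered ring is opened at Ca–Cb. It is closed by a Nozaki–Hiyama–Kishi reaction of an enol triflate onto an aldehyde, and Cb is then fixed by oxidation and CBS reduction.
3. The open chain is cut at Co–Cp. A syn-selective alkoxyallylboration joins a cyclopentanecarbaldehyde to a 2-alkylallyl MOM ether made from (S)-citronellol (source of Ce). It sets Co, Cp and the Ch methylidene in one step.
4. The all-cis Cn/Cj/Ck triad comes from three groups that each enter anti on a cyclopentene ester: isopropenyl anti to a silyloxy group (Cj), methyl anti to isopropenyl (Cn), and palladium-borne hydride anti to isopropenyl (Ck).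
5. Ring order: cyclopentane (present from the start), thirteen-membered ring (step 20), then cyclohexene and eleven-membered ring together (step 24).

Key step: step 24

Assumption: methyl 3-oxocyclopent-1-ene-1-carboxylate, 2-bromoprop-2-en-1-ol and (−)-Ipc2BOMe are taken as purchasable. β denotes the cyclopentane face that carries the Cn methyl group, and α the opposite face.

Step 1
Reactants: 1 methyl 3-oxocyclopent-1-ene-1-carboxylate
Product: 2 methyl (3S)-3-hydroxycyclopent-1-ene-1-carboxylate
Conditions: (R)-Me-CBS oxazaborolidine (10 mol%), catecholborane, toluene, −78 °C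
Reagents that add atoms: none
Why: Corey–Bakshi–Shibata reduction of a cyclic enone, in which the alkene arm acts as the large substituent, so the (R)-catalyst should deliver hydride to the face giving the (3S)-carbinol (future Ck, oxygen β), the source of absolute configuration for the ring.

Step 2
Reactants: 2 methyl (3S)-3-hydroxycyclopent-1-ene-1-carboxylate
Product: 3 methyl (3S)-3-[(tert-butyldimethylsilyl)oxy]cyclopent-1-ene-1-carboxylate
Conditions: TBSCl, imidazole, DMF, rt
Reagents that add atoms: tert-butyldimethylsilyl chloride CC(C)(C)[Si](C)(C)Cl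
Why: Routine silylation, which installs the bulky group that shields the β face of the enoate in step 3.

Step 3
Reactants: 3 methyl (3S)-3-[(tert-butyldimethylsilyl)oxy]cyclopent-1-ene-1-carboxylate; 4 isopropenylmagnesium bromide
Product: 6 methyl (2R,3S)-3-[(tert-butyldimethylsilyl)oxy]-2-(prop-1-en-2-yl)cyclopentane-1-carboxylate (both C1 epimers), via silyl ketene acetal 5 (not isolated)
Conditions: CuBr·SMe2 (20 mol%), Me3SiCl, THF, −78 → −30 °C; aq NH4Cl
Reagents that add atoms: none
Why: Copper-catalysed, Me3SiCl-accelerated conjugate addition of a Grignard reagent to an enoate; the nucleophile should enter anti to the vicinal silyloxy group and so fix Cj (isopropenyl α), and the ester-bearing centre does not matter because step 4 erases it.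

Step 4
Reactants: 6 methyl (2R,3S)-3-[(tert-butyldimethylsilyl)oxy]-2-(prop-1-en-2-yl)cyclopentane-1-carboxylate
Product: 8 methyl (1S,2S,3S)-3-[(tert-butyldimethylsilyl)oxy]-1-methyl-2-(prop-1-en-2-yl)cyclopentane-1-carboxylate, via lithium enolate 7 (not isolated)
Conditions: LDA, THF, −78 °C; MeI, DMPU, −78 → −20 °C
Reagents that add atoms: iodomethane CI
Why: Alkylation of a cyclopentanecarboxylate enolate, in which MeI should approach planar Cn anti to the adjacent isopropenyl group, placing the methyl β and the ester carbon (Co) α, cis to the isopropenyl group.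

Step 5
Reactants: 8 methyl (1S,2S,3S)-3-[(tert-butyldimethylsilyl)oxy]-1-methyl-2-(prop-1-en-2-yl)cyclopentane-1-carboxylate
Product: 9 [(1S,2S,3S)-3-[(tert-butyldimethylsilyl)oxy]-1-methyl-2-(prop-1-en-2-yl)cyclopentyl]methanol
Conditions: i-Bu2AlH (2.5 equiv), CH2Cl2, −78 → 0 °C
Reagents that add atoms: none
Why: Hydride reduction of an ester to the primary alcohol, with the silyl ether and the isolated olefin inert.

Step 6
Reactants: 9 [(1S,2S,3S)-3-[(tert-butyldimethylsilyl)oxy]-1-methyl-2-(prop-1-en-2-yl)cyclopentyl]methanol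
Product: 10 (1S,2S,3S)-3-[(tert-butyldimethylsilyl)oxy]-1-methyl-2-(prop-1-en-2-yl)cyclopentane-1-carbaldehyde
Conditions: Dess–Martin periodinane, NaHCO3, CH2Cl2, 0 °C → rt
Reagents that add atoms: none
Why: Dess–Martin oxidation, giving an aldehyde that has no α-hydrogen and therefore cannot epimerise.

Step 7
Reactants: 11 (S)-citronellol
Product: 12 (6S)-8-bromo-2,6-dimethyloct-2-ene
Conditions: CBr4, PPh3, CH2Cl2, 0 °C
Reagents that add atoms: tetrabromomethane BrC(Br)(Br)Br
Why: Appel reaction of a primary alcohol, which leaves the chiral-pool centre (Ce) and the trisubstituted olefin untouched.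

Step 8
Reactants: 12 (6S)-8-bromo-2,6-dimethyloct-2-ene
Product: 14 (4S)-6-bromo-1,1-dimethoxy-4-methylhexane, via bromo aldehyde 13 (not isolated)
Conditions: O3, CH2Cl2/MeOH, −78 °C; Me2S; then HC(OMe)3, TsOH (cat.), rt
Reagents that add atoms: trimethyl orthoformate COC(OC)OC
Why: Ozonolysis with reductive work-up followed by acid-catalysed acetalisation in the same flask, which turns citronellol C6 into masked Cb while the primary bromide survives.

Step 9
Reactants: 15 2-bromoprop-2-en-1-ol
Product: 16 2-bromo-3-(methoxymethoxy)prop-1-ene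
Conditions: MOMCl, i-Pr2NEt, CH2Cl2, 0 °C → rt
Reagents that add atoms: chloromethyl methyl ether COCCl
Why: Routine MOM protection, which supplies the ether oxygen that later directs the α-lithiation.

Step 10
Reactants: 14 (4S)-6-bromo-1,1-dimethoxy-4-methylhexane; 16 2-bromo-3-(methoxymethoxy)prop-1-ene
Product: 18 (5R)-8,8-dimethoxy-2-[(methoxymethoxy)methyl]-5-methyloct-1-ene, via Grignard reagent 17 (not isolated)
Conditions: Mg, THF, 40 °C; then 16, PdCl2(dppf) (3 mol%), THF, 0 °C → rt
Reagents that add atoms: none
Why: Kumada–Corriu coupling of a primary alkyl Grignard reagent with a 2-bromoalkene forms Cg–Ch, the wide-bite dppf ligand suppresses β-hydride elimination, and both acetals tolerate the reagent.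

Step 11
Reactants: 18 (5R)-8,8-dimethoxy-2-[(methoxymethoxy)methyl]-5-methyloct-1-ene; 10 (1S,2S,3S)-3-[(tert-butyldimethylsilyl)oxy]-1-methyl-2-(prop-1-en-2-yl)cyclopentane-1-carbaldehyde
Product: 22 (1R,2R,6R)-1-[(1S,2S,3S)-3-[(tert-butyldimethylsilyl)oxy]-1-methyl-2-(prop-1-en-2-yl)cyclopentyl]-9,9-dimethoxy-2-(methoxymethoxy)-6-methyl-3-methylidenenonan-1-ol, via allyllithium 19 (not isolated), via allylborane 20 (not isolated), via borinate 21 (not isolated)
Conditions: 18, s-BuLi, THF, −78 °C; (−)-Ipc2BOMe; BF3·OEt2; 10, −78 °C → rt; NaOH, H2O2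
Reagents that add atoms: none
Why: Brown alkoxyallylboration, in which oxygen-guided α-lithiation and borylation at the CH2 terminus give the allylborane with the alkoxy group cis to the CH2B arm, its chair transition state gives the syn (threo) Co/Cp pair, and the isopinocampheyl groups derived from (+)-α-pinene select the aldehyde face leading to (R)-Co and hence (R)-Cp while the allyl shift creates the Ch methylidene.

Step 12
Reactants: 22 the Co alcohol from step 11
Product: 23 Co,Cp-bis(methoxymethyl) ether of 22
Conditions: MOMCl, i-Pr2NEt, Bu4NI (cat.), ClCH2CH2Cl, 60 °C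
Reagents that add atoms: chloromethyl methyl ether COCCl
Why: MOM protection of the hindered carbinol, which gives two small, identical acetal groups next to the Ch methylidene that crowd the later metathesis less than silyl ethers and can be removed together.

Step 13
Reactants: 23 Co,Cp-bis(methoxymethyl) ether
Product: 24 cyclopentanol (Ck–OH β) with Co,Cp-bis(MOM) ether and Cb dimethyl acetal intact
Conditions: Bu4NF, THF, rt → 40 °C
Reagents that add atoms: none
Why: Fluoride cleavage of the only silyl ether, with the acetals and olefins inert.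

Step 14
Reactants: 24 cyclopentanol
Product: 25 cyclopentanone (Ck=O; Cj isopropenyl α)
Conditions: Dess–Martin periodinane, NaHCO3, CH2Cl2, 0 °C; used without chromatography
Reagents that add atoms: none
Why: Buffered Dess–Martin oxidation, whose neutral conditions should keep the α-isopropenyl centre Cj from epimerising or moving into conjugation.

Step 15
Reactants: 25 cyclopentanone
Product: 27 tertiary allylic methyl carbonate (at Ck: vinyl β and OCO2Me α), via magnesium alkoxide 26 (not isolated)
Conditions: CH2=CHMgBr, LaCl3·2LiCl (30 mol%), THF, −78 → 0 °C; then ClCO2Me, 0 °C → rt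
Reagents that add atoms: vinylmagnesium bromide C=C[Mg]Br; methyl chloroformate COC(=O)Cl
Why: Lanthanide-assisted 1,2-addition of a vinyl Grignard reagent, which limits enolisation; attack should come from the β face anti to the isopropenyl group, the alkoxide is trapped as the carbonate, and this carbinol centre is replaced in step 16.

Step 16
Reactants: 27 tertiary allylic methyl carbonate
Product: 28 Ck-vinyl compound (vinyl α and cis to both the isopropenyl group and the Co arm; Ck–H β)
Conditions: Pd2(dba)3·CHCl3 (2.5 mol%), n-Bu3P (10 mol%), HCO2H, Et3N, THF, rt → 40 °C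
Reagents that add atoms: none
Why: Tsuji-type palladium–formate hydrogenolysis of an allylic carbonate, in which zerovalent palladium ionises the carbonate to a π-allyl complex held on the less hindered β face (anti to the leaving group and to the isopropenyl group), formate loses CO2, and with n-Bu3P the hydride passes from the metal to the more substituted terminus Ck, which should give the terminal vinyl group with H β and Ca α.

Step 17
Reactants: 28 Ck-vinyl compound
Product: 29 Ck-acetyl compound (methyl ketone; Ca=O and C19 as CH3)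
Conditions: PdCl2 (10 mol%), Cu(OAc)2 (20 mol%), O2 (1 atm), DMA/H2O 7:1, rt
Reagents that add atoms: water O
Why: Wacker–Tsuji oxidation, selective for the only monosubstituted olefin over the two geminally disubstituted ones, with Cu(OAc)2 in place of CuCl keeping the medium free of HCl for the acetals.

Step 18
Reactants: 29 Ck-acetyl compound
Product: 31 enol triflate Ck–C(OTf)=CH2, via potassium enolate 30 (not isolated)
Conditions: KN(SiMe3)2, THF, −78 °C; PhNTf2, −78 → 0 °C
Reagents that add atoms: N-phenylbis(trifluoromethanesulfonimide) O=S(=O)(N(c1ccccc1)S(=O)(=O)C(F)(F)F)C(F)(F)F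
Why: Kinetic deprotonation at the unhindered methyl group followed by O-sulfonylation gives the terminal enol triflate without touching the Ck–H.

Step 19
Reactants: 31 enol triflate
Product: 32 seco-aldehyde (Cb=O) bearing the Ca enol triflate
Conditions: PPTS (cat.), acetone/H2O, 45 °C
Reagents that add atoms: water O
Why: Mild hydrolysis of a dimethyl acetal, with the MOM ethers, the enol triflate and the olefins stable at this acidity.

Step 20
Reactants: 32 seco-aldehyde
Product: 33 thirteen-membered allylic alcohol (bicyclo[10.2.1]pentadecane triene; both Cb epimers)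
Conditions: CrCl2 (10 equiv), NiCl2 (0.1 equiv), DMF, 2 mM, syringe pump, rt
Reagents that add atoms: none
Why: Nozaki–Hiyama–Kishi macrocyclisation, in which nickel inserts into the C–OTf bond, the alkenyl group passes to chromium and adds chemoselectively to the unhindered aldehyde to form Ca–Cb, and the new centre Cb need not be controlled because step 21 erases it.

Step 21
Reactants: 33 thirteen-membered allylic alcohol
Product: 34 thirteen-membered α-methylene ketone (Cb=O)
Conditions: Dess–Martin periodinane, NaHCO3, CH2Cl2, 0 °C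
Reagents that add atoms: none
Why: Buffered Dess–Martin oxidation converges both epimers on one enone without shifting the exocyclic olefin.

Step 22
Reactants: 34 thirteen-membered α-methylene ketone
Product: 35 thirteen-membered (Cb R)-allylic alcohol
Conditions: (S)-Me-CBS oxazaborolidine (1 equiv), catecholborane, toluene, −78 °C
Reagents that add atoms: none
Why: Corey–Bakshi–Shibata reduction under reagent control, in which the α-branched alkenyl group (Ca) is the large and the Cc methylene the small substituent, so the (S)-catalyst should give (R)-Cb, and catecholborane does not hydroborate the olefins at this temperature.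

Step 23
Reactants: 35 thirteen-membered (Cb R)-allylic alcohol
Product: 36 thirteen-membered triene acetate (metathesis precursor; Co,Cp-bis(MOM) ether)
Conditions: Ac2O, DMAP (cat.), pyridine, rt
Reagents that add atoms: acetic anhydride CC(=O)OC(C)=O
Why: Routine acetylation with retention at Cb.

Step 24
Reactants: 36 thirteen-membered triene acetate
Product: 37 Co,Cp-bis(methoxymethyl) ether of the target
Conditions: RuCl2[1,3-bis(2-methylphenyl)imidazolidin-2-ylidene](=CH-C6H4-2-O-i-Pr) (3 × 5 mol%), 1,4-benzoquinone (10 mol%), toluene, 2 mM, 100 °C, argon sparge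
Reagents that add atoms: none
Why: The phosphine-free ruthenium benzylidene exchanges onto the least encumbered geminal olefin, the Ch methylidene (its neighbour Cg is unbranched), and the resulting Ru=Ch alkylidene adds across the Cj isopropenyl C=C; cycloreversion of the metallacyclobutane gives Ch=Ci and Ru=CH2, which carries the chain with loss of ethylene, and entry through the isopropenyl group leads to the same product. The closest known reaction type is ring-closing metathesis of two 1,1-disubstituted olefins to a tetrasubstituted cyclohexene, for which the o-tolyl analogue of the second-generation Hoveyda–Grubbs catalyst is preferred because mesityl arms crowd the disubstituted carbene. The cyclohexene (Ch, Ci, Cj, Cn, Co, Cp) closes as a six-membered ring across the macrocycle, helped by the isopropenyl group on the one-atom bridge Cj pointing towards the Co–Cp–Ch arm on the α face. The eleven-membered ring (Ca–Ck) is what remains of the thirteen-membered ring, and its olefin is E because Cg and Cj are forced trans once Cp and Cj are cis in the six-membered ring. No stereocentre is formed or touched. The step needs chemoselectivity among three geminal olefins: pairing the Ca methylidene with the isopropenyl group would give a cyclobutene, pairing it with the Ch methylidene would give a tetrasubstituted cycloheptene, and the Ca olefin sits between two branched carbons (Ck, Cb) and is deactivated by the allylic acetate, so six-ring closure should be the fastest productive path, while such olefins do not homodimerise.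

Step 25
Reactants: 37 Co,Cp-bis(methoxymethyl) ether of the target
Product: 38 target CNP0192310.3
Conditions: ZnBr2, n-PrSH, CH2Cl2, 0 °C
Reagents that add atoms: none
Why: Lewis acid/thiol cleavage of MOM ethers at the O–CH2–O carbon, short and cold enough that the allylic acetate, the allylic Cp carbinol and both olefins should survive.

**Compound list**

1 | methyl 3-oxocyclopent-1-ene-1-carboxylate | COC(=O)C1=CC(=O)CC1 | starting material
2 | methyl (3S)-3-hydroxycyclopent-1-ene-1-carboxylate | COC(=O)C1=C[C@@H](O)CC1 | intermediate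
3 | methyl (3S)-3-[(tert-butyldimethylsilyl)oxy]cyclopent-1-ene-1-carboxylate | COC(=O)C1=C[C@@H](O[Si](C)(C)C(C)(C)C)CC1 | intermediate
4 | isopropenylmagnesium bromide | CC(=C)[Mg]Br | starting material
5 | silyl ketene acetal of 6 (not isolated) | COC(O[Si](C)(C)C)=C1CC[C@H](O[Si](C)(C)C(C)(C)C)[C@H]1C(C)=C | intermediate
6 | methyl (2R,3S)-3-[(tert-butyldimethylsilyl)oxy]-2-(prop-1-en-2-yl)cyclopentane-1-carboxylate, C1 epimers | COC(=O)C1CC[C@H](O[Si](C)(C)C(C)(C)C)[C@H]1C(C)=C | intermediate
7 | lithium enolate of 6 (not isolated) | COC([O-])=C1CC[C@H](O[Si](C)(C)C(C)(C)C)[C@H]1C(C)=C.[Li+] | intermediate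
8 | methyl (1S,2S,3S)-3-[(tert-butyldimethylsilyl)oxy]-1-methyl-2-(prop-1-en-2-yl)cyclopentane-1-carboxylate | COC(=O)[C@@]1(C)CC[C@H](O[Si](C)(C)C(C)(C)C)[C@H]1C(C)=C | intermediate
9 | [(1S,2S,3S)-3-[(tert-butyldimethylsilyl)oxy]-1-methyl-2-(prop-1-en-2-yl)cyclopentyl]methanol | OC[C@@]1(C)CC[C@H](O[Si](C)(C)C(C)(C)C)[C@H]1C(C)=C | intermediate
10 | (1S,2S,3S)-3-[(tert-butyldimethylsilyl)oxy]-1-methyl-2-(prop-1-en-2-yl)cyclopentane-1-carbaldehyde | O=C[C@@]1(C)CC[C@H](O[Si](C)(C)C(C)(C)C)[C@H]1C(C)=C | intermediate
11 | (S)-citronellol | OCC[C@@H](C)CCC=C(C)C | starting material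
12 | (6S)-8-bromo-2,6-dimethyloct-2-ene | BrCC[C@@H](C)CCC=C(C)C | intermediate
13 | (4S)-6-bromo-4-methylhexanal (not isolated) | BrCC[C@@H](C)CCC=O | intermediate
14 | (4S)-6-bromo-1,1-dimethoxy-4-methylhexane | BrCC[C@@H](C)CCC(OC)OC | intermediate
15 | 2-bromoprop-2-en-1-ol | OCC(Br)=C | starting material
16 | 2-bromo-3-(methoxymethoxy)prop-1-ene | COCOCC(Br)=C | intermediate
17 | [(3S)-6,6-dimethoxy-3-methylhexyl]magnesium bromide (not isolated) | COC(OC)CC[C@H](C)CC[Mg]Br | intermediate
18 | (5R)-8,8-dimethoxy-2-[(methoxymethoxy)methyl]-5-methyloct-1-ene | COCOCC(=C)CC[C@@H](C)CCC(OC)OC | intermediate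
19 | α-lithiated allyl MOM ether from 18 (not isolated) | [Li]C(OCOC)C(=C)CC[C@@H](C)CCC(OC)OC | intermediate
20 | γ-(methoxymethoxy)allyl-diisopinocampheylborane, OMOM cis to CH2B (not isolated) | COCO/C=C(\CB([C@@H]1C[C@@H]2C[C@H]([C@H]1C)C2(C)C)[C@@H]1C[C@@H]2C[C@H]([C@H]1C)C2(C)C)CC[C@@H](C)CCC(OC)OC | intermediate
21 | diisopinocampheylborinate of 22 (not isolated) | COC(OC)CC[C@H](C)CCC(=C)[C@@H](OCOC)[C@H](OB([C@@H]2C[C@@H]3C[C@H]([C@H]2C)C3(C)C)[C@@H]2C[C@@H]3C[C@H]([C@H]2C)C3(C)C)[C@@]1(C)CC[C@H](O[Si](C)(C)C(C)(C)C)[C@H]1C(C)=C | intermediate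
22 | (1R,2R,6R)-1-[(1S,2S,3S)-3-[(tert-butyldimethylsilyl)oxy]-1-methyl-2-(prop-1-en-2-yl)cyclopentyl]-9,9-dimethoxy-2-(methoxymethoxy)-6-methyl-3-methylidenenonan-1-ol | COC(OC)CC[C@H](C)CCC(=C)[C@@H](OCOC)[C@H](O)[C@@]1(C)CC[C@H](O[Si](C)(C)C(C)(C)C)[C@H]1C(C)=C | intermediate
23 | Co,Cp-bis(MOM) ether of 22 | COC(OC)CC[C@H](C)CCC(=C)[C@@H](OCOC)[C@H](OCOC)[C@@]1(C)CC[C@H](O[Si](C)(C)C(C)(C)C)[C@H]1C(C)=C | intermediate
24 | cyclopentanol (Ck–OH β) from 23 | COC(OC)CC[C@H](C)CCC(=C)[C@@H](OCOC)[C@H](OCOC)[C@@]1(C)CC[C@H](O)[C@H]1C(C)=C | intermediate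
25 | cyclopentanone (Ck=O) | COC(OC)CC[C@H](C)CCC(=C)[C@@H](OCOC)[C@H](OCOC)[C@@]1(C)CCC(=O)[C@H]1C(C)=C | intermediate
26 | bromomagnesium alkoxide of the Ck vinyl carbinol (not isolated) | COC(OC)CC[C@H](C)CCC(=C)[C@@H](OCOC)[C@H](OCOC)[C@@]1(C)CC[C@@](C=C)(O[Mg]Br)[C@H]1C(C)=C | intermediate
27 | tertiary allylic methyl carbonate (Ck: vinyl β, OCO2Me α) | COC(OC)CC[C@H](C)CCC(=C)[C@@H](OCOC)[C@H](OCOC)[C@@]1(C)CC[C@@](C=C)(OC(=O)OC)[C@H]1C(C)=C | intermediate
28 | Ck-vinyl compound (vinyl α, all-cis triad) | COC(OC)CC[C@H](C)CCC(=C)[C@@H](OCOC)[C@H](OCOC)[C@@]1(C)CC[C@@H](C=C)[C@H]1C(C)=C | intermediate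
29 | Ck-acetyl compound | COC(OC)CC[C@H](C)CCC(=C)[C@@H](OCOC)[C@H](OCOC)[C@@]1(C)CC[C@@H](C(C)=O)[C@H]1C(C)=C | intermediate
30 | terminal potassium enolate of 29 (not isolated) | COC(OC)CC[C@H](C)CCC(=C)[C@@H](OCOC)[C@H](OCOC)[C@@]1(C)CC[C@@H](C(=C)[O-])[C@H]1C(C)=C.[K+] | intermediate
31 | enol triflate acetal | COC(OC)CC[C@H](C)CCC(=C)[C@@H](OCOC)[C@H](OCOC)[C@@]1(C)CC[C@@H](C(=C)OS(=O)(=O)C(F)(F)F)[C@H]1C(C)=C | intermediate
32 | seco-aldehyde enol triflate | O=CCC[C@H](C)CCC(=C)[C@@H](OCOC)[C@H](OCOC)[C@@]1(C)CC[C@@H](C(=C)OS(=O)(=O)C(F)(F)F)[C@H]1C(C)=C | intermediate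
33 | thirteen-membered allylic alcohol, Cb epimers | C=C1C(O)CC[C@H](C)CCC(=C)[C@@H](OCOC)[C@H](OCOC)[C@@]2(C)CC[C@@H]1[C@H]2C(C)=C | intermediate
34 | thirteen-membered α-methylene ketone | C=C1C(=O)CC[C@H](C)CCC(=C)[C@@H](OCOC)[C@H](OCOC)[C@@]2(C)CC[C@@H]1[C@H]2C(C)=C | intermediate
35 | thirteen-membered (Cb R)-allylic alcohol | C=C1[C@H](O)CC[C@H](C)CCC(=C)[C@@H](OCOC)[C@H](OCOC)[C@@]2(C)CC[C@@H]1[C@H]2C(C)=C | intermediate
36 | thirteen-membered triene acetate, Co,Cp-bis(MOM) ether (metathesis precursor) | C=C1[C@H](OC(C)=O)CC[C@H](C)CCC(=C)[C@@H](OCOC)[C@H](OCOC)[C@@]2(C)CC[C@@H]1[C@H]2C(C)=C | intermediate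
37 | Co,Cp-bis(MOM) ether of the target (metathesis product) | C=C1[C@H](OC(C)=O)CC[C@H](C)CCC2=C(C)[C@@H]3[C@H]1CC[C@]3(C)[C@@H](OCOC)[C@@H]2OCOC | intermediate
38 | CNP0192310.3 (Cb R, Ce R, Cj S, Ck R, Cn S, Co R, Cp R) | C=C1[C@H](OC(C)=O)CC[C@H](C)CCC2=C(C)[C@@H]3[C@H]1CC[C@]3(C)[C@@H](O)[C@@H]2O | target

**Step counts**

- Total step count: 25.
- Longest linear sequence: 21 (steps 1–6 and 11–25).

**Steps most likely to fail**

1. **Step 24.**
   - What may go wrong: the catalyst may not turn over, because both partners are geminally disubstituted and carry allylic branching. Slow turnover at 100 °C allows decay to ruthenium hydrides that shift the olefins, and closure onto the Ca olefin to a seven-membered ring may compete.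
   - Fallback: the order of ring closure is inverted. The fallback sets out from enol triflate acetal 31, whose only metathesis-active olefins are the Ch methylidene and the isopropenyl group. The same ruthenium catalyst closes the cyclohexene on the flexible open chain to hydrindene acetal F1. PPTS in wet acetone frees hydrindene aldehyde F2. CrCl2/NiCl2 then closes the eleven-membered ring at Ca–Cb to tricyclic allylic alcohol F3. Dess–Martin oxidation gives tricyclic enone F4, and (S)-Me-CBS with catecholborane gives tricyclic (R)-alcohol F5. Acetylation returns to the route at 37.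

2. **Step 11.**
   - What may go wrong: addition to the neopentyl aldehyde may be too slow for the bulky borane. Lithiation may stray to the Cg allylic position, and loss of the enol ether geometry would erode the syn selectivity.
   - Fallback: the Co–Cp bond is made by an auxiliary-controlled glycolate aldol and the chain is attached afterwards. The fallback sets out from aldehyde 10. The dibutylboron enolate of (S)-4-benzyl-3-[(methoxymethoxy)acetyl]-1,3-oxazolidin-2-one (Bu2BOTf, Et3N) gives Evans syn aldol adduct F6. AlMe3 with MeONHMe·HCl gives hydroxy Weinreb amide F7, and MOMCl gives bis(MOM) Weinreb amide F8. Grignard reagent 17 adds once to give Ch ketone F9. Wittig methylenation (Ph3P=CH2, THF, −78 → 0 °C) returns to the route at 23.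

3. **Step 16.**
   - What may go wrong: the π-allyl complex may lose a β-hydrogen to give dienes. Hydride may go to the CH2 terminus and give the ethylidene isomer, or it may be delivered with poor facial selectivity at Ck.
   - Fallback: Ca is attached by cross-coupling and Ck is set by conjugate reduction. The fallback sets out from ketone 25. Kinetic deprotonation at Cl (LDA, then PhNTf2) gives ring enol triflate F10. Stille coupling with tributyl(1-ethoxyvinyl)stannane (Pd(PPh3)4, LiCl, THF, reflux) gives ethoxydiene F11. Oxalic acid on silica gel hydrolyses the enol ether alone to acetylcyclopentene F12. Conjugate reduction with [(Ph3P)CuH]6 in toluene containing t-BuOH, with protonation of the enolate from the open β face, returns to the route at 29.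

**Further compounds**

F1 | step 24 | hydrindene acetal (cyclohexene closed, enol triflate and dimethyl acetal intact) | COC(OC)CC[C@H](C)CCC1=C(C)[C@@H]2[C@H](C(=C)OS(=O)(=O)C(F)(F)F)CC[C@]2(C)[C@@H](OCOC)[C@@H]1OCOC
F2 | step 24 | hydrindene aldehyde | O=CCC[C@H](C)CCC1=C(C)[C@@H]2[C@H](C(=C)OS(=O)(=O)C(F)(F)F)CC[C@]2(C)[C@@H](OCOC)[C@@H]1OCOC
F3 | step 24 | tricyclic allylic alcohol, Cb epimers | C=C1C(O)CC[C@H](C)CCC2=C(C)[C@@H]3[C@H]1CC[C@]3(C)[C@@H](OCOC)[C@@H]2OCOC
F4 | step 24 | tricyclic enone | C=C1C(=O)CC[C@H](C)CCC2=C(C)[C@@H]3[C@H]1CC[C@]3(C)[C@@H](OCOC)[C@@H]2OCOC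
F5 | step 24 | tricyclic (R)-alcohol | C=C1[C@H](O)CC[C@H](C)CCC2=C(C)[C@@H]3[C@H]1CC[C@]3(C)[C@@H](OCOC)[C@@H]2OCOC
F6 | step 11 | Evans syn aldol adduct (2S,3R) | O=C1OC[C@H](Cc2ccccc2)N1C(=O)[C@@H](OCOC)[C@H](O)[C@@]1(C)CC[C@H](O[Si](C)(C)C(C)(C)C)[C@H]1C(C)=C
F7 | step 11 | hydroxy Weinreb amide | CON(C)C(=O)[C@@H](OCOC)[C@H](O)[C@@]1(C)CC[C@H](O[Si](C)(C)C(C)(C)C)[C@H]1C(C)=C
F8 | step 11 | bis(MOM) Weinreb amide | CON(C)C(=O)[C@@H](OCOC)[C@H](OCOC)[C@@]1(C)CC[C@H](O[Si](C)(C)C(C)(C)C)[C@H]1C(C)=C
F9 | step 11 | Ch ketone | COC(OC)CC[C@H](C)CCC(=O)[C@@H](OCOC)[C@H](OCOC)[C@@]1(C)CC[C@H](O[Si](C)(C)C(C)(C)C)[C@H]1C(C)=C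
F10 | step 16 | ring enol triflate (Ck=Cl) | COC(OC)CC[C@H](C)CCC(=C)[C@@H](OCOC)[C@H](OCOC)[C@@]1(C)CC=C(OS(=O)(=O)C(F)(F)F)[C@H]1C(C)=C
F11 | step 16 | ethoxydiene | COC(OC)CC[C@H](C)CCC(=C)[C@@H](OCOC)[C@H](OCOC)[C@@]1(C)CC=C(C(=C)OCC)[C@H]1C(C)=C
F12 | step 16 | acetylcyclopentene | COC(OC)CC[C@H](C)CCC(=C)[C@@H](OCOC)[C@H](OCOC)[C@@]1(C)CC=C(C(C)=O)[C@H]1C(C)=C
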